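**Plan**

- Retrosynthesis: acetate, angelate and the ring methyl (late cuprate) come off first. The tricycle is then cut in one stroke at two bonds: (i) the bond from the carbinol carbon CH(OH) to the methyl-bearing quaternary cyclobutane carbon, and (ii) the cyclobutane bond from the ketone α-carbon to the CH that carries the C(CH3)(CH2OAc) carbon. A 4-substituted 3-methylcyclohex-2-enone remains.
- Enabling feature: the γ-hydroxy ketone O=C–Cα–Cβ(CH3)–CH(OH) allows a reductive aldehyde–enone union that leaves an enolate exactly at Cα. The angelate-bearing carbon is 1,3 to the cyclobutane CH across the quaternary C(CH3)(CH2OAc) carbon, so its oxygen can be tied to that CH as a 2,4-cis oxetane: folding template, strain-loaded leaving group anti to the enolate, and future ester oxygen.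
- Forward: chain stereodiad by iridium-catalysed tert-(hydroxy)prenylation; cyclohexenyl unit by allylchromium addition; oxetane; enone; one-flask SmI2/Et3SiCl cascade closing the seven-membered ring and then the cyclobutane; Saegusa–Ito/cuprate for the last methyl; angelate, then acetate.
- Stereochemistry: catalyst control (chain); Felkin–Anh/syn allyl transfer (ring-junction CH and oxetane CH); tether and SN2 inversion (quaternary and cyclobutane carbons); samarium chelate (carbinol); face bias of the bicyclo[3.1.1]heptenone (ring methyl).

Key step: step 10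

Assumption: the (R)-Tol-BINAP form of the iridium catalyst is taken to give the (S)-carbinol 3 with the secondary OH anti to the CH2OH arm, as in related transfer-hydrogenative allylations; if the sense is opposite, the (S)-ligand is used.

**Route**

Step 1
Reactants: 1 3,3-diethoxypropan-1-ol; 2 2-methyl-2-vinyloxirane (racemic)
Product: 3 (2S,3S)-5,5-diethoxy-2-methyl-2-vinylpentane-1,3-diol
Conditions: [Ir(cod)Cl]2 (cat.), (R)-Tol-BINAP, 4-cyano-3-nitrobenzoic acid, K3PO4 (cat.), THF, 60 °C
Reagents that add atoms: none
Why: Iridium-catalysed transfer-hydrogenative tert-(hydroxy)prenylation: the alcohol is dehydrogenated to the aldehyde, which the (E)-σ-allyliridium from the vinyl epoxide attacks at its fully substituted terminus through a closed chair transition state, so the quaternary carbon should form with the secondary OH anti to the CH2OH arm and the ligand sets the absolute configuration.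

Step 2
Reactants: 3 (2S,3S)-5,5-diethoxy-2-methyl-2-vinylpentane-1,3-diol
Product: 4 (3S,4S)-1,1-diethoxy-4-methyl-4-[(triisopropylsilyloxy)methyl]hex-5-en-3-ol
Conditions: i-Pr3SiCl, imidazole, DMF, 0 → 23 °C
Reagents that add atoms: triisopropylsilyl chloride CC(C)[Si](Cl)(C(C)C)C(C)C
Why: Selective silylation of the primary hydroxyl by a bulky chlorosilane; the secondary neopentyl-type hydroxyl should stay free.

Step 3
Reactants: 4 (3S,4S)-1,1-diethoxy-4-methyl-4-[(triisopropylsilyloxy)methyl]hex-5-en-3-ol
Product: 5 methanesulfonate of 4 (configuration retained)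
Conditions: MsCl, Et3N, CH2Cl2, 0 °C
Reagents that add atoms: methanesulfonyl chloride CS(Cl)(=O)=O
Why: Sulfonylation of the remaining secondary hydroxyl with retention, which makes this carbon the electrophile of the later oxetane closure.

Step 4
Reactants: 5 methanesulfonate of 4
Product: 7 (2S,3S)-5,5-diethoxy-3-(methanesulfonyloxy)-2-methyl-2-[(triisopropylsilyloxy)methyl]pentanal, via ozonide 6 (not isolated)
Conditions: O3, CH2Cl2, −78 °C; then PPh3
Reagents that add atoms: ozone [O-][O+]=O
Why: Ozonolysis with reductive work-up cleaves the only alkene to an α-quaternary aldehyde that cannot epimerise.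

Step 5
Reactants: 7 the α-quaternary aldehyde; 8 3-bromocyclohexene (racemic)
Product: 10 homoallylic alcohol (CHO of 7 turned into CH(OH)-cyclohex-2-en-1-yl; carbinol and ring CH syn), via allylchromium 9 (not isolated)
Conditions: CrCl2, THF, 0 → 23 °C
Reagents that add atoms: none
Why: Nozaki–Hiyama–Kishi-type allylation: the ring-constrained (Z)-allylchromium adds through a chair (Zimmerman–Traxler) transition state, which should give the syn relation of the two new stereocentres, on the Felkin–Anh face of the aldehyde (nucleophile anti to the mesyloxy-bearing branch, passing the methyl group).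

Step 6
Reactants: 10 homoallylic alcohol
Product: 11 2-(cyclohex-2-en-1-yl)-4-(2,2-diethoxyethyl)-3-methyl-3-[(triisopropylsilyloxy)methyl]oxetane (the substituents at C-2 and C-4 and the CH2O arm at C-3 on one face)
Conditions: KN(SiMe3)2, THF, 0 → 40 °C
Reagents that add atoms: none
Why: Intramolecular Williamson etherification (4-exo-tet): the alkoxide displaces the neighbouring secondary mesylate with inversion, which should give the 2,4-cis oxetane; closure across the quaternary carbon is helped by the gem-disubstituent effect.

Step 7
Reactants: 11 the all-cis oxetane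
Product: 12 4-(oxetan-2-yl)cyclohex-2-en-1-one derived from 11 (other groups unchanged)
Conditions: CrO3, 3,5-dimethylpyrazole, CH2Cl2, −20 °C
Reagents that add atoms: chromium trioxide O=[Cr](=O)=O
Why: Chromium trioxide–dimethylpyrazole allylic oxidation should take the ring CH2 next to the unsubstituted alkene carbon (the other allylic position is a hindered tertiary CH), giving the enone without touching a stereocentre.

Step 8
Reactants: 12 the cyclohexenone
Product: 14 3-methyl-4-(oxetan-2-yl)cyclohex-2-en-1-one, via silyl enol ether 13 (not isolated)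
Conditions: Me2CuLi, Me3SiCl, THF, −78 °C; then Pd(OAc)2, MeCN, 23 °C
Reagents that add atoms: lithium dimethylcuprate [Li+].C[Cu-]C
Why: Cuprate conjugate addition with silyl trapping, then Saegusa–Ito oxidation of the regiodefined silyl enol ether, should return the enone with its β-methyl group; the stereocentre made at the β-carbon is erased again.

Step 9
Reactants: 14 the 3-methyl enone
Product: 15 aldehyde (diethyl acetal of 14 turned into CHO)
Conditions: PPTS, acetone/H2O, 50 °C
Reagents that add atoms: water O
Why: Acid-catalysed acetal hydrolysis under buffered conditions that should leave the tetrasubstituted oxetane, the enone and the silyl ether intact.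

Step 10
Reactants: 15 the oxetanyl enone aldehyde
Product: 17 tricyclic keto alcohol (triethylsilyl ether at the new carbinol; free OH at the former oxetane carbon; CH2OSi(i-Pr)3 arm), via bis(triethylsilyl) compound 16 (not isolated)
Conditions: SmI2, Et3SiCl, THF, −78 → 23 °C; aq. NaHCO3
Reagents that add atoms: chlorotriethylsilane CC[Si](Cl)(CC)CC
Why: Proposed new method: SmI2 reduces the aldehyde to a samarium ketyl that adds 7-exo-trig to the enone β-carbon, a second electron gives the samarium enolate, and Et3SiCl caps the alkoxide and the enolate oxygen (closest known type: SmI2 ketyl–enone reductive cyclization with chlorosilane trapping). On warming, the trivalent samarium halide formed in the reduction activates the oxetane, and the regiodefined silyl enol ether opens it at the ring-bearing carbon in a 4-exo-tet Mukaiyama-type alkylation (closest known types: samarium-iodide-promoted Mukaiyama reactions, Lewis-acid opening of oxetanes by enol silanes and enolates, 4-exo-tet epoxide openings to cyclobutanes); the oxetane strain pays for the cyclobutane. The 2,4-cis oxetane holds aldehyde and enone on one face, so the seven-membered ring should close cis to the oxetanyl carbon, which fixes the quaternary carbon; a samarium chelate between ketyl oxygen and enone oxygen should set the carbinol. The cyclobutane CH is set by inversion, the oxygen leaving anti to the enolate carbon and ending as the free secondary alcohol. Needed selectivities and what secures them: C- over O-alkylation (O-attack would need a bridgehead enol ether); the ring-bearing oxetane carbon (the backside of the other cannot be reached through the new ring); the α- not α′-enolate (made by conjugate addition, no proton source); and no attack of the carbinol oxygen on the oxetane (it is silylated first).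

Step 11
Reactants: 17 tricyclic keto alcohol
Product: 19 bicyclo[3.1.1]hept-3-en-2-one form of 17 with the free OH as trimethylsilyl ether, via silyl enol ether 18 (not isolated)
Conditions: Me3SiOTf, Et3N, CH2Cl2, 0 °C; then Pd(OAc)2, MeCN, 23 °C
Reagents that add atoms: trimethylsilyl trifluoromethanesulfonate C[Si](C)(C)OS(=O)(=O)C(F)(F)F
Why: Saegusa–Ito oxidation: soft enolisation can only go towards the CH2 because the other α-carbon is a bridgehead of the bicyclo[3.1.1]heptanone, so silyl enol ether and enone are regiodefined; the free hydroxyl is silylated in passing.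

Step 12
Reactants: 19 the tricyclic enone
Product: 21 ring-methylated hydroxy ketone (free OH at the future angelate carbon), via trimethylsilyl ether 20 (not isolated)
Conditions: Me2CuLi, Et2O, −78 → −30 °C; then 0.5 M HCl, THF, 0 °C
Reagents that add atoms: lithium dimethylcuprate [Li+].C[Cu-]C
Why: Cuprate conjugate addition should occur anti to the one-carbon bridge whose methyl group hangs over the enone (the face bias known from verbenone-type bicyclo[3.1.1]heptenones), placing the new methyl cis to the other bridge as required; dilute acid cleaves only the trimethylsilyl ether.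

Step 13
Reactants: 21 ring-methylated hydroxy ketone
Product: 22 angelate of 21
Conditions: angelic acid, 2,4,6-trichlorobenzoyl chloride, Et3N, toluene, 23 °C; then 21, 80 °C
Reagents that add atoms: angelic acid C/C=C(/C)C(O)=O
Why: Yamaguchi esterification: the mixed anhydride acylates the only free hydroxyl, and base-poor conditions should limit Z→E isomerisation to the tiglate.

Step 14
Reactants: 22 angelate
Product: 23 diol (angelate kept; secondary carbinol and CH2OH free)
Conditions: HF·pyridine, THF, 0 → 23 °C
Reagents that add atoms: none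
Why: Fluoride-mediated cleavage of both silyl ethers, to which the ester and the ketone are inert.

Step 15
Reactants: 23 diol
Product: 24 CNP0212099.1 (target)
Conditions: AcCl, 2,4,6-collidine, CH2Cl2, −78 °C
Reagents that add atoms: acetyl chloride CC(Cl)=O
Why: Selective acylation: at low temperature the primary hydroxyl should be acetylated far faster than the hindered secondary one next to the quaternary cyclobutane carbon.

**Compound list**

1 | 3,3-diethoxypropan-1-ol | OCCC(OCC)OCC | starting material
2 | 2-methyl-2-vinyloxirane (racemic) | CC1(C=C)CO1 | starting material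
3 | (2S,3S)-5,5-diethoxy-2-methyl-2-vinylpentane-1,3-diol | CCOC(OCC)C[C@H](O)[C@](C)(CO)C=C | intermediate
4 | (3S,4S)-1,1-diethoxy-4-methyl-4-[(triisopropylsilyloxy)methyl]hex-5-en-3-ol | CCOC(OCC)C[C@H](O)[C@](C)(CO[Si](C(C)C)(C(C)C)C(C)C)C=C | intermediate
5 | methanesulfonate of 4 | CCOC(OCC)C[C@H](OS(C)(=O)=O)[C@](C)(CO[Si](C(C)C)(C(C)C)C(C)C)C=C | intermediate
6 | 1,2,4-trioxolane (secondary ozonide) of 5 | CCOC(OCC)C[C@H](OS(C)(=O)=O)[C@](C)(CO[Si](C(C)C)(C(C)C)C(C)C)C1OCOO1 | intermediate
7 | (2S,3S)-5,5-diethoxy-3-(methanesulfonyloxy)-2-methyl-2-[(triisopropylsilyloxy)methyl]pentanal | CCOC(OCC)C[C@H](OS(C)(=O)=O)[C@](C)(CO[Si](C(C)C)(C(C)C)C(C)C)C=O | intermediate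
8 | 3-bromocyclohexene (racemic) | BrC1C=CCCC1 | starting material
9 | cyclohex-2-en-1-ylchromium dichloride | Cl[Cr](Cl)C1C=CCCC1 | intermediate
10 | homoallylic alcohol, syn carbinol/ring CH, Felkin at the quaternary carbon | CCOC(OCC)C[C@H](OS(C)(=O)=O)[C@](C)(CO[Si](C(C)C)(C(C)C)C(C)C)[C@@H](O)[C@@H]1CCCC=C1 | intermediate
11 | all-cis 2-(cyclohex-2-en-1-yl)-4-(2,2-diethoxyethyl)-3-methyl-3-[(triisopropylsilyloxy)methyl]oxetane | CCOC(OCC)C[C@H]1O[C@@H]([C@@H]2CCCC=C2)[C@@]1(C)CO[Si](C(C)C)(C(C)C)C(C)C | intermediate
12 | 4-(oxetan-2-yl)cyclohex-2-en-1-one from 11 | CCOC(OCC)C[C@H]1O[C@@H]([C@@H]2CCC(=O)C=C2)[C@@]1(C)CO[Si](C(C)C)(C(C)C)C(C)C | intermediate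
13 | trimethylsilyl enol ether after methyl addition (methyl trans to the oxetanyl group) | CCOC(OCC)C[C@H]1O[C@@H]([C@@H]2CCC(O[Si](C)(C)C)=C[C@H]2C)[C@@]1(C)CO[Si](C(C)C)(C(C)C)C(C)C | intermediate
14 | 3-methyl-4-(oxetan-2-yl)cyclohex-2-en-1-one | CCOC(OCC)C[C@H]1O[C@@H]([C@@H]2CCC(=O)C=C2C)[C@@]1(C)CO[Si](C(C)C)(C(C)C)C(C)C | intermediate
15 | oxetanyl enone aldehyde (key-step substrate) | O=CC[C@H]1O[C@@H]([C@@H]2CCC(=O)C=C2C)[C@@]1(C)CO[Si](C(C)C)(C(C)C)C(C)C | intermediate
16 | bis(triethylsilyl) compound: seven-membered ring closed, triethylsilyl enol ether, oxetane intact | CC[Si](CC)(CC)O[C@@H]1C[C@H]2O[C@@H]([C@@H]3CCC(O[Si](CC)(CC)CC)=C[C@@]31C)[C@@]2(C)CO[Si](C(C)C)(C(C)C)C(C)C | intermediate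
17 | tricyclic keto alcohol (OSiEt3 at the carbinol, free OH, CH2OSi(i-Pr)3) | O[C@@H]1C[C@@H](O[Si](CC)(CC)CC)[C@]2(C)[C@@H]3[C@@H]([C@H]2C(=O)CC3)[C@@]1(C)CO[Si](C(C)C)(C(C)C)C(C)C | intermediate
18 | trimethylsilyl enol ether and trimethylsilyl ether of 17 | C[Si](C)(C)O[C@@H]1C[C@@H](O[Si](CC)(CC)CC)[C@]2(C)[C@@H]3[C@@H]([C@H]2C(O[Si](C)(C)C)=CC3)[C@@]1(C)CO[Si](C(C)C)(C(C)C)C(C)C | intermediate
19 | tricyclic enone, trimethylsilyl ether | C[Si](C)(C)O[C@@H]1C[C@@H](O[Si](CC)(CC)CC)[C@]2(C)[C@@H]3[C@@H]([C@H]2C(=O)C=C3)[C@@]1(C)CO[Si](C(C)C)(C(C)C)C(C)C | intermediate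
20 | ring-methylated ketone, trimethylsilyl ether | C[Si](C)(C)O[C@@H]1C[C@@H](O[Si](CC)(CC)CC)[C@]2(C)[C@@H]3[C@@H]([C@H]2C(=O)C[C@H]3C)[C@@]1(C)CO[Si](C(C)C)(C(C)C)C(C)C | intermediate
21 | ring-methylated hydroxy ketone | O[C@@H]1C[C@@H](O[Si](CC)(CC)CC)[C@]2(C)[C@@H]3[C@@H]([C@H]2C(=O)C[C@H]3C)[C@@]1(C)CO[Si](C(C)C)(C(C)C)C(C)C | intermediate
22 | angelate of 21 | C/C=C(/C)C(=O)O[C@@H]1C[C@@H](O[Si](CC)(CC)CC)[C@]2(C)[C@@H]3[C@@H]([C@H]2C(=O)C[C@H]3C)[C@@]1(C)CO[Si](C(C)C)(C(C)C)C(C)C | intermediate
23 | desilylated angelate diol | C/C=C(/C)C(=O)O[C@@H]1C[C@@H](O)[C@]2(C)[C@@H]3[C@@H]([C@H]2C(=O)C[C@H]3C)[C@@]1(C)CO | intermediate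
24 | CNP0212099.1 | C/C=C(/C)C(=O)O[C@@H]1C[C@@H](O)[C@]2(C)[C@@H]3[C@@H]([C@H]2C(=O)C[C@H]3C)[C@@]1(C)COC(C)=O | target

**Step count and risks**

Total step count: 15. Longest linear sequence: 15 steps (1 → 24).

Steps most likely to fail:

1. Step 10 (proposed new method). The sequence may stop after the seven-membered ring because the silyl enol ether does not engage the oxetane; silyl halide may open the oxetane; or reductive dimerisation of the aldehyde may outrun the 7-exo closure. Fallback, from 15 back to 17: the cascade is divided into isolated operations of known type. 15 is cyclised with SmI2/Et3SiCl at −78 °C and worked up cold, so that the bis(triethylsilyl) compound 16 is isolated. MeLi (THF, −78 → 0 °C) then cleaves only the silyl enol ether to the regiodefined lithium enolate, and BF3·OEt2 at −78 °C promotes the enolate opening of the oxetane, as for lithium nucleophiles with oxetanes. Aqueous work-up gives 17.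

2. Step 6. Fragmentation of the γ-sulfonyloxy alkoxide (cleavage of the bond between carbinol and quaternary carbon) or elimination of the mesylate may compete with the four-membered ring closure. Fallback, from 4 back to 11: the mesylation is omitted and no alkoxide is ever formed. Ozonolysis of 4 (O3; PPh3) gives the hydroxy aldehyde F1, and allylchromium addition as in step 5 gives the diol F2. Redox cyclodehydration (PPh3, DIAD, THF; Mitsunobu-type) activates the less encumbered carbinol, the one bearing the 2,2-diethoxyethyl chain, and the other hydroxyl displaces it with inversion to give 11.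

3. Step 5. Facial discrimination at the α-quaternary aldehyde may be insufficient, or the syn preference may erode. Fallback, from 7 back to 10: substrate control is replaced by reagent control. Enantioenriched pinacol cyclohex-2-en-1-ylboronate (the enantiomer whose chair transition state places the ring stereocentre as in 10), with Sc(OTf)3 in CH2Cl2 at −78 °C, adds by allylboration with 1,3-chirality transfer; aqueous work-up gives 10.

Further compounds
F1 | step 6 | (2S,3S)-5,5-diethoxy-3-hydroxy-2-methyl-2-[(triisopropylsilyloxy)methyl]pentanal | CCOC(OCC)C[C@H](O)[C@](C)(CO[Si](C(C)C)(C(C)C)C(C)C)C=O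
F2 | step 6 | diol: 10 with free OH in place of the mesylate | CCOC(OCC)C[C@H](O)[C@](C)(CO[Si](C(C)C)(C(C)C)C(C)C)[C@@H](O)[C@@H]1CCCC=C1
F0 | step 10 | none | none
F0 | step 5 | none | none
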